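**Strategy**

The route rests on opening ring A at the C4–C5 bond and ring B at the C9–C10 bond, so that the labdane core becomes an acyclic diene 2-methyl-3-oxo ester. The feature exploited is the quaternary C4 of ring A, which carries the C19 ester and adjoins C3: a temporary C3 ketone turns C4 into a stabilised radical. One oxidative radical bicyclization then closes rings A and B, sets C4, C5, C9 and C10 and leaves the C8(17) exocyclic alkene. The precursor is a geranylacetone-derived chain with the ester as a (−)-8-phenylmenthyl auxiliary and C13 masked as a dioxolane. Deoxygenation at C3, side-chain olefination and exchange of the auxiliary for methyl complete the synthesis.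

Key step: step 6

Remark on numbering: labdane numbering is used (decalin C1–C10, exocyclic methylene C17, C18 and C19 on C4, C20 on C10, side chain C11–C16); the target is methyl 15-(hexadecanoyloxy)labda-8(17),13E-dien-19-oate with 4β-CO2Me, 5α-H, 9α-H and 10β-CH3.

Assumption: the (1R,2S,5R)-8-phenylmenthyl ester is taken to direct the bicyclization to the 5α-H, 10β-methyl series; should the sense prove opposite, the (1S,2R,5S) auxiliary would be used with no other change.

**Route**

Step 1
Reactants: 1 (E)-geranylacetone
Product: 2 2-[(3E)-4,8-dimethylnona-3,7-dien-1-yl]-2-methyl-1,3-dioxolane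
Conditions: ethylene glycol, PPTS (cat.), benzene, reflux, Dean–Stark
Reagents that add atoms: ethylene glycol OCCO
Why: Acid-catalysed ketalisation with azeotropic removal of water masks the methyl ketone against the later dianion chemistry, and the mild acid should leave both trisubstituted alkenes and their geometry untouched.

Step 2
Reactants: 2 geranylacetone ethylene ketal
Product: 3 (2E,6E)-2,6-dimethyl-9-(2-methyl-1,3-dioxolan-2-yl)nona-2,6-dien-1-ol
Conditions: SeO2 (cat.), t-BuOOH (in decane), CH2Cl2, 0 °C to rt
Reagents that add atoms: tert-butyl hydroperoxide CC(C)(C)OO (oxygen source); selenium dioxide O=[Se]=O (transfers the oxygen)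
Why: SeO2-catalysed allylic oxidation (ene reaction then [2,3]-sigmatropic shift) should attack the more electron-rich terminal trisubstituted alkene at its (E)-methyl group and give the (E)-allylic alcohol.

Step 3
Reactants: 3 allylic alcohol
Product: 4 2-[(3E,7E)-9-bromo-4,8-dimethylnona-3,7-dien-1-yl]-2-methyl-1,3-dioxolane
Conditions: CBr4, PPh3, 2,6-lutidine (cat.), CH2Cl2, 0 °C
Reagents that add atoms: carbon tetrabromide BrC(Br)(Br)Br
Why: Appel bromination under near-neutral conditions should convert the primary allylic alcohol into the bromide by SN2 displacement of the alkoxyphosphonium ion without allylic transposition or loss of the ketal.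

Step 4
Reactants: 5 (1R,2S,5R)-(−)-8-phenylmenthol; 6 methyl 2-methyl-3-oxobutanoate
Product: 7 (1R,2S,5R)-8-phenylmenthyl 2-methyl-3-oxobutanoate (mixture of epimers at the alpha carbon)
Conditions: DMAP (cat.), toluene, reflux, 4 Å molecular sieves
Reagents that add atoms: none
Why: DMAP-catalysed transesterification of an enolisable beta-keto ester should load the auxiliary, and the epimeric alpha carbon is irrelevant because it later becomes a planar radical centre.

Step 5
Reactants: 7 auxiliary 2-methylacetoacetate; 4 allylic bromide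
Product: 9 (1R,2S,5R)-8-phenylmenthyl (6E,10E)-2,6,10-trimethyl-13-(2-methyl-1,3-dioxolan-2-yl)-3-oxotrideca-6,10-dienoate, via dilithium dienolate 8 (not isolated)
Conditions: LDA (2.1 equiv), THF, −78 to 0 °C; then 4, 0 °C to rt; H2O
Reagents that add atoms: none
Why: Acetoacetate dianion alkylation should take place in an SN2 reaction at the more basic terminal carbanion of the dienolate, which leaves the alpha-methyl beta-keto ester unit intact and both alkenes E.

Step 6
Reactants: 9 diene keto ester
Product: 11 (−)-8-phenylmenthyl 3,13-dioxo-14,15-dinorlabd-8(17)-en-19-oate, via bicyclic dioxolane 10 (not isolated)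
Conditions: Mn(OAc)3·2H2O (2.2 equiv), Cu(OAc)2·H2O (1 equiv, turned over by Mn(OAc)3), degassed AcOH, 25–50 °C; then 1 M aq. HCl, THF, rt
Reagents that add atoms: water O
Why: Mn(OAc)3 should form the trivalent manganese enolate of the 2-methyl-3-oxo ester and by electron transfer give the C4 radical, which adds to C5 of the (E)-C5=C10 alkene; the tertiary C10 radical then adds to C9 of the (E)-C8=C9 alkene, and the tertiary C8 radical is oxidised by divalent copper through an alkylcopper species that loses a hydrogen of the C17 methyl to give the exocyclic alkene. The closest known reaction type is the oxidative free-radical polycyclization of unsaturated 2-alkylacetoacetates with Mn(OAc)3 and Cu(OAc)2, including its 8-phenylmenthyl ester auxiliary version. Ring A closes 6-endo-trig through the C4–C5 bond and ring B closes 6-endo-trig through the C10–C9 bond in a chair–chair array. C5 and C10 (trans ring fusion) and C9 (equatorial side chain) follow from the E geometry of both alkenes in that array, C4 follows from the preferred geometry of the ketone-in-ring radical, which places the ester axial and cis to the C10 methyl, and the absolute sense comes from the phenyl group of the auxiliary covering one face of the planar dicarbonyl radical. The step needs the cascade to stop after two rings and to end as the 8(17)-alkene: the side chain carries only a ketal at C13 and no third alkene, and copper-mediated oxidation of a tertiary radical favours loss of hydrogen from the less substituted methyl position. Aqueous HCl then unmasks the C13 ketone in the same flask.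

Step 7
Reactants: 11 bicyclic diketo ester
Product: 12 15-ethyl 19-[(−)-8-phenylmenthyl] 3-oxolabda-8(17),13E-diene-15,19-dioate
Conditions: (EtO)2P(O)CH2CO2Et, NaH, THF, 0 °C to rt
Reagents that add atoms: triethyl phosphonoacetate CCOC(=O)CP(=O)(OCC)OCC
Why: Horner–Wadsworth–Emmons olefination should occur only at the unhindered C13 methyl ketone (the C3 ketone is flanked by the quaternary C4) and should favour the (E)-enoate through equilibration of the adducts, the minor Z isomer being removed by chromatography.

Step 8
Reactants: 12 keto diester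
Product: 14 15-ethyl 19-[(−)-8-phenylmenthyl] labda-8(17),13E-diene-15,19-dioate, via C3 tosylhydrazone 13 (not isolated)
Conditions: TsNHNH2, EtOH, reflux; concentrate; catecholborane, CHCl3, 0 °C to rt; then NaOAc·3H2O, reflux
Reagents that add atoms: none
Why: Tosylhydrazone formation followed by catecholborane reduction (hydride addition to C=N, then acetate-induced loss of sulfinate and of N2 from the diazene) should remove the C3 oxygen under non-acidic conditions that spare the exocyclic alkene, the enoate and both esters.

Step 9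
Reactants: 14 diester
Product: 15 labda-8(17),13E-diene-15,19-diol (agathadiol)
Conditions: LiAlH4, THF, 0 °C then reflux; H2O, aq. NaOH work-up
Reagents that add atoms: none
Why: LiAlH4 should reduce the conjugated ethyl ester by 1,2-addition to the (E)-allylic alcohol at 0 °C and the hindered axial C19 ester to the neopentyl alcohol at reflux, which releases auxiliary 5 for recovery and touches no stereocentre.

Step 10
Reactants: 15 agathadiol; 16 palmitoyl chloride
Product: 17 19-hydroxylabda-8(17),13E-dien-15-yl hexadecanoate
Conditions: 16 (1.05 equiv), pyridine, CH2Cl2, −20 to 0 °C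
Reagents that add atoms: none
Why: Acylation with a slight excess of acid chloride at low temperature should discriminate the unhindered allylic C15 hydroxyl from the axial neopentyl C19 hydroxyl on steric grounds.

Step 11
Reactants: 17 C19 alcohol
Product: 19 15-(hexadecanoyloxy)labda-8(17),13E-dien-19-oic acid, via C19 aldehyde 18 (not isolated)
Conditions: Jones reagent (CrO3, H2SO4, H2O; stock solution), acetone, 0 °C
Reagents that add atoms: water O
Why: Jones oxidation should take the neopentyl alcohol through the aldehyde and its hydrate to the acid in cold acetone within minutes, conditions under which the allylic ester and the two isolated alkenes are expected to survive.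

Step 12
Reactants: 19 C19 acid
Product: 20 methyl 15-(hexadecanoyloxy)labda-8(17),13E-dien-19-oate (target)
Conditions: MeI, K2CO3, DMF, rt
Reagents that add atoms: iodomethane CI
Why: SN2 O-alkylation of the potassium carboxylate by MeI is insensitive to the steric hindrance at the acyl carbon and should leave the palmitate untouched.

**Compound list**

1 | (E)-geranylacetone, (5E)-6,10-dimethylundeca-5,9-dien-2-one | CC(=O)CC/C=C(\C)CCC=C(C)C | starting material
2 | 2-[(3E)-4,8-dimethylnona-3,7-dien-1-yl]-2-methyl-1,3-dioxolane | CC1(CC/C=C(\C)CCC=C(C)C)OCCO1 | intermediate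
3 | (2E,6E)-2,6-dimethyl-9-(2-methyl-1,3-dioxolan-2-yl)nona-2,6-dien-1-ol | CC1(CC/C=C(\C)CC/C=C(\C)CO)OCCO1 | intermediate
4 | 2-[(3E,7E)-9-bromo-4,8-dimethylnona-3,7-dien-1-yl]-2-methyl-1,3-dioxolane | CC1(CC/C=C(\C)CC/C=C(\C)CBr)OCCO1 | intermediate
5 | (1R,2S,5R)-(−)-8-phenylmenthol | CC(C)(c1ccccc1)[C@@H]1CC[C@@H](C)C[C@H]1O | starting material
6 | methyl 2-methyl-3-oxobutanoate | COC(=O)C(C)C(C)=O | starting material
7 | (1R,2S,5R)-8-phenylmenthyl 2-methyl-3-oxobutanoate (alpha-epimer mixture) | CC(=O)C(C)C(=O)O[C@@H]1C[C@H](C)CC[C@H]1C(C)(C)c1ccccc1 | intermediate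
8 | dilithium dienolate of 7 | [Li+].[Li+].C=C([O-])C(C)=C([O-])O[C@@H]1C[C@H](C)CC[C@H]1C(C)(C)c1ccccc1 | intermediate (not isolated)
9 | (1R,2S,5R)-8-phenylmenthyl (6E,10E)-2,6,10-trimethyl-13-(2-methyl-1,3-dioxolan-2-yl)-3-oxotrideca-6,10-dienoate (C2-epimer mixture) | CC1(CC/C=C(\C)CC/C=C(\C)CCC(=O)C(C)C(=O)O[C@@H]2C[C@H](C)CC[C@H]2C(C)(C)c2ccccc2)OCCO1 | intermediate
10 | (−)-8-phenylmenthyl 13,13-(ethylenedioxy)-3-oxo-14,15-dinorlabd-8(17)-en-19-oate (4β-ester, 5α-H, 9α-H, 10β-CH3) | C=C1CC[C@@H]2[C@](C)(CCC(=O)[C@]2(C)C(=O)O[C@@H]3C[C@H](C)CC[C@H]3C(C)(C)c3ccccc3)[C@H]1CCC4(C)OCCO4 | intermediate (not isolated)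
11 | (−)-8-phenylmenthyl 3,13-dioxo-14,15-dinorlabd-8(17)-en-19-oate (4β-ester, 5α-H, 9α-H, 10β-CH3) | C=C1CC[C@@H]2[C@](C)(CCC(=O)[C@]2(C)C(=O)O[C@@H]3C[C@H](C)CC[C@H]3C(C)(C)c3ccccc3)[C@H]1CCC(C)=O | intermediate
12 | 15-ethyl 19-[(−)-8-phenylmenthyl] 3-oxolabda-8(17),13E-diene-15,19-dioate | C=C1CC[C@@H]2[C@](C)(CCC(=O)[C@]2(C)C(=O)O[C@@H]3C[C@H](C)CC[C@H]3C(C)(C)c3ccccc3)[C@H]1CC/C(C)=C/C(=O)OCC | intermediate
13 | C3 tosylhydrazone of 12 | C=C1CC[C@@H]2[C@](C)(CCC(=NNS(=O)(=O)c3ccc(C)cc3)[C@]2(C)C(=O)O[C@@H]3C[C@H](C)CC[C@H]3C(C)(C)c3ccccc3)[C@H]1CC/C(C)=C/C(=O)OCC | intermediate (not isolated)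
14 | 15-ethyl 19-[(−)-8-phenylmenthyl] labda-8(17),13E-diene-15,19-dioate | C=C1CC[C@@H]2[C@](C)(CCC[C@]2(C)C(=O)O[C@@H]3C[C@H](C)CC[C@H]3C(C)(C)c3ccccc3)[C@H]1CC/C(C)=C/C(=O)OCC | intermediate
15 | labda-8(17),13E-diene-15,19-diol (agathadiol) | C=C1CC[C@@H]2[C@](C)(CCC[C@]2(C)CO)[C@H]1CC/C(C)=C/CO | intermediate
16 | palmitoyl chloride (hexadecanoyl chloride) | CCCCCCCCCCCCCCCC(=O)Cl | starting material
17 | 19-hydroxylabda-8(17),13E-dien-15-yl hexadecanoate | C=C1CC[C@@H]2[C@](C)(CCC[C@]2(C)CO)[C@H]1CC/C(C)=C/COC(=O)CCCCCCCCCCCCCCC | intermediate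
18 | 19-oxolabda-8(17),13E-dien-15-yl hexadecanoate | C=C1CC[C@@H]2[C@](C)(CCC[C@]2(C)C=O)[C@H]1CC/C(C)=C/COC(=O)CCCCCCCCCCCCCCC | intermediate (not isolated)
19 | 15-(hexadecanoyloxy)labda-8(17),13E-dien-19-oic acid | C=C1CC[C@@H]2[C@](C)(CCC[C@]2(C)C(=O)O)[C@H]1CC/C(C)=C/COC(=O)CCCCCCCCCCCCCCC | intermediate
20 | methyl 15-(hexadecanoyloxy)labda-8(17),13E-dien-19-oate | C=C1CC[C@@H]2[C@](C)(CCC[C@]2(C)C(=O)OC)[C@H]1CC/C(C)=C/COC(=O)CCCCCCCCCCCCCCC | target

**Step count**

Total steps: 12. Longest linear sequence: 11 steps (steps 1–3 and 5–12, from 1).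

**Steps most likely to fail, with fallbacks**

Step 6. Facial discrimination by the auxiliary may be insufficient, the C10 radical may be oxidised before ring B closes, or the copper-mediated termination may remove a ring hydrogen and give an endocyclic alkene. The fallback separates radical generation from termination by a group-transfer cascade. It sets out from 9, which is selenenylated at the alpha carbon (NaH, PhSeCl, THF, 0 °C) to the alpha-phenylseleno keto ester F1. Irradiation of F1 in the presence of a chelating Lewis acid (Mg(ClO4)2 or Yb(OTf)3, CH2Cl2–toluene, low temperature) should trigger the phenylseleno-group-transfer tandem radical cyclization under control of the same auxiliary and give the C8 tertiary selenide F2. Oxidation of F2 with H2O2 and pyridine and syn-elimination of the selenoxide toward the C17 methyl would give 10, which is hydrolysed as in step 6. The fallback comes back to the route at 11.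

Step 8. Hydrazone formation at the hindered C3 carbonyl may be slow, and the reduction may be diverted into elimination to a ring A alkene. The fallback is a radical deoxygenation that sets out from 12. NaBH4 in MeOH at 0 °C reduces only the C3 ketone to the 3β-alcohol F3 (either epimer serves). 1,1'-Thiocarbonyldiimidazole with DMAP in warm toluene gives the imidazolylthiocarbonate F4 under non-basic conditions that avoid retro-aldol cleavage. Barton–McCombie reduction of F4 (Bu3SnH, AIBN, toluene, reflux) comes back to the route at 14.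

Step 11. The oxidation may stall at the hindered aldehyde, or the acidic medium may move the exocyclic double bond into the ring. The fallback sets out from 17 and splits the oxidation into two neutral stages: Dess–Martin periodinane buffered with NaHCO3 in CH2Cl2 gives aldehyde 18, now isolated, and chlorite oxidation (NaClO2, NaH2PO4, 2-methyl-2-butene, t-BuOH–H2O) comes back to the route at 19.

**Further compounds**

F1 | step 6 | (−)-8-phenylmenthyl (6E,10E)-2,6,10-trimethyl-13-(2-methyl-1,3-dioxolan-2-yl)-3-oxo-2-(phenylselanyl)trideca-6,10-dienoate | CC1(CC/C=C(\C)CC/C=C(\C)CCC(=O)C(C)([Se]c2ccccc2)C(=O)O[C@@H]2C[C@H](C)CC[C@H]2C(C)(C)c2ccccc2)OCCO1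
F2 | step 6 | (−)-8-phenylmenthyl 13,13-(ethylenedioxy)-3-oxo-8-(phenylselanyl)-14,15-dinorlabdan-19-oate (C8 epimers) | CC1([Se]c4ccccc4)CC[C@@H]2[C@](C)(CCC(=O)[C@]2(C)C(=O)O[C@@H]3C[C@H](C)CC[C@H]3C(C)(C)c3ccccc3)[C@H]1CCC5(C)OCCO5
F3 | step 8 | 15-ethyl 19-[(−)-8-phenylmenthyl] 3β-hydroxylabda-8(17),13E-diene-15,19-dioate | C=C1CC[C@@H]2[C@](C)(CC[C@H](O)[C@]2(C)C(=O)O[C@@H]3C[C@H](C)CC[C@H]3C(C)(C)c3ccccc3)[C@H]1CC/C(C)=C/C(=O)OCC
F4 | step 8 | 15-ethyl 19-[(−)-8-phenylmenthyl] 3β-[(1H-imidazol-1-ylcarbonothioyl)oxy]labda-8(17),13E-diene-15,19-dioate | C=C1CC[C@@H]2[C@](C)(CC[C@H](OC(=S)n3ccnc3)[C@]2(C)C(=O)O[C@@H]3C[C@H](C)CC[C@H]3C(C)(C)c3ccccc3)[C@H]1CC/C(C)=C/C(=O)OCC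
F0 | step 11 | none | none
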